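(The numbers are those of an exercise; the run is a simulation.)

The question is how much of the charged enzyme stands unbound at 50 % conversion, and what extra enzyme does to the rate there.

starting material 0.20 M; enzyme 9.7 × 10⁻⁴ mol%; added ligand 2.4 µM

    starting material + enzyme → target + enzyme, rate k1*[starting material]^3*[enzyme]/(1 + ([starting material]/Kh1)^3) (Kh1 = 0.289 M, k1 = 3.46 × 10⁷ M⁻³ s⁻¹)
    enzyme + added ligand ⇌ idle complex, settled at all times (K2 = 6.9 × 10⁶ M⁻¹)

- the form that holds most of the catalyst when 50 % of the starting material are converted (idle complex / enzyme)
- its share of the catalyst then
- apparent order in enzyme when 50 % of the starting material are converted (percent change of the rate of making target for one percent more enzyme charged)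
- factor on the rate of making target when 50 % of the starting material are converted if enzyme is charged twice over

1. The flask holds 1.94 µM of enzyme against 2.4 µM of added ligand. The reciprocal of the balance constant, the dissociation constant, is 0.145 µM.

2. As a first guess, the ligand charge exceeds the enzyme charge, and the dissociation constant is smaller than the excess of 0.460 µM. So the enzyme is taken as bound, with that excess as c(added ligand).

3. The balance then gives c(enzyme) near 0.465 µM.

4. The weak link is step 2: this c(enzyme) is about as large as the excess, and each enzyme left unbound leaves a ligand unbound too. Reforged, c(added ligand) equals the excess plus c(enzyme), and the balance becomes a quadratic with the root c(enzyme) = 0.308 µM.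

5. The free share, the part of the enzyme charge left unbound, is then 15.9 %. Idle complex, an off-cycle form, holds the other 84.1 %. Neither starting material nor target enters the balance, so conversion does not move this share.

6. At fixed conversion the rate follows c(enzyme), so no time course is needed. Differentiating the quadratic gives an order of 2.34. With the charge doubled, the root is 1.67 µM, a factor of 5.42.

7. The forecast agrees with this reckoning: idle complex at 84 %, order 2.3, factor 5.4, on the ground that “the ligand titrates out most of the enzyme”.

8. The simulation gives idle complex at 84.1 %, order 2.3, factor 5.43.

The free share stands in the flask as 15.9 % of the catalyst, and enzyme reads 15.9 % after 2.00 s and 15.9 % after 200 s. The same run without the association of enzyme and added ligand goes, at 50 % conversion, at 6.30 times the actual rate, and one over the free share is 6.29. Without that association the apparent order in enzyme falls from 2.3 to 1.0.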